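**Retrosynthetic overview**

- The strategy rests on one feature: in ring C the aryl ketone bond C4–C4a lies ortho to the ether oxygen O1 on ring A. Ring C is therefore closed last, by bromine–lithium exchange at C4a and intramolecular acylation by an N-methoxy-N-methylamide, on an open-chain aryl ether in which C2 is already (S).
- The C8 prenyl group comes from the C7 phenol after ring C closure, by O-(1,1-dimethylallyl)ation and aromatic Claisen rearrangement.
- The C2–O1 bond and the (S) centre come from an iridium-catalysed branched allylic etherification of a chromanyl cinnamyl-type carbonate with a 2-bromo-5-silyloxyphenoxide; the vinyl group is then converted to CH2C(=O)N(OMe)Me.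
- Ring order: ring D (the dimethyldihydropyran fused to ring B) first, from 4-bromophenol and isoprene; rings A and B come from the aromatic starting materials; ring C last.

Key step: step 10

Remark 1: the C7 oxygen is carried as a triisopropylsilyl ether, which should resist phenoxide, perborate and organolithium conditions better than a smaller silyl group.
Remark 2: the (Sa,S,S) phosphoramidite is assumed to give the (S) ether, as expected for heteroatom nucleophiles on aryl-substituted allyl carbonates; if a first run shows the opposite sense, the antipodal ligand is used.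

**Route**

Step 1
Reactants: 1 4-bromophenol; 2 isoprene
Product: 4 6-bromo-2,2-dimethylchroman, via 4-bromo-2-prenylphenol 3 (not isolated)
Conditions: AgOTf (5 mol%), isoprene (3 equiv), ClCH2CH2Cl, rt → 50 °C
Reagents that add atoms: none
Why: Acid-type (metal triflate) Friedel–Crafts prenylation ortho to the hydroxyl (the para position is blocked by bromine) followed by Markovnikov hydroalkoxylation of the trisubstituted alkene should close ring D as the 2,2-dimethylchroman.

Step 2
Reactants: 4 6-bromo-2,2-dimethylchroman; 5 ethyl acrylate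
Product: 6 ethyl (E)-3-(2,2-dimethylchroman-6-yl)acrylate
Conditions: Pd(OAc)2 (2 mol%), P(o-tol)3 (6 mol%), Et3N, DMF, 100 °C
Reagents that add atoms: none
Why: Heck reaction of the aryl bromide with the acrylate should give the (E)-cinnamate through syn insertion and syn β-hydride elimination, the chroman ether being inert.

Step 3
Reactants: 6 ethyl (E)-3-(2,2-dimethylchroman-6-yl)acrylate
Product: 7 (E)-3-(2,2-dimethylchroman-6-yl)prop-2-en-1-ol
Conditions: i-Bu2AlH (2.3 equiv), CH2Cl2, −78 °C; aq. potassium sodium tartrate work-up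
Reagents that add atoms: none
Why: 1,2-Reduction of the conjugated ester by the aluminium hydride at low temperature should give the allylic alcohol without touching the alkene.

Step 4
Reactants: 7 (E)-3-(2,2-dimethylchroman-6-yl)prop-2-en-1-ol
Product: 8 (E)-3-(2,2-dimethylchroman-6-yl)allyl methyl carbonate
Conditions: ClCO2Me, pyridine, CH2Cl2, 0 °C
Reagents that add atoms: methyl chloroformate, COC(=O)Cl
Why: O-Acylation of the primary allylic alcohol with a chloroformate gives the methyl carbonate that serves as the leaving group in the allylic substitution.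

Step 5
Reactants: 9 4-bromoresorcinol
Product: 10 2-bromo-5-(triisopropylsilyloxy)phenol
Conditions: i-Pr3SiCl (1.0 equiv), imidazole, CH2Cl2, −20 → 0 °C
Reagents that add atoms: triisopropylsilyl chloride, CC(C)[Si](Cl)(C(C)C)C(C)C
Why: Silyl ether formation with the bulky chlorosilane should take the unhindered hydroxyl para to bromine, since the other hydroxyl is flanked by and hydrogen-bonded to the ortho bromine.

Step 6
Reactants: 8 (E)-3-(2,2-dimethylchroman-6-yl)allyl methyl carbonate; 10 2-bromo-5-(triisopropylsilyloxy)phenol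
Product: 12 (S)-6-{1-[2-bromo-5-(triisopropylsilyloxy)phenoxy]prop-2-en-1-yl}-2,2-dimethylchroman, via lithium aryloxide 11 (not isolated)
Conditions: 10, LiN(SiMe3)2 (1.0 equiv), THF, 0 °C; then 8, [Ir(cod)Cl]2 (2 mol%), (Sa,S,S)-O,O'-(1,1'-binaphthyl-2,2'-diyl) N,N-bis(1-phenylethyl)phosphoramidite (4 mol%; catalyst pre-activated with n-PrNH2, volatiles removed), THF, rt
Reagents that add atoms: none
Why: Iridium-catalysed asymmetric allylic etherification: the aryloxide attacks the aryl-substituted terminus of the cyclometalated iridium–phosphoramidite allyl complex from outside the metal to give the branched ether, and the ligand-defined face of attack sets the future C2 as (S).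

Step 7
Reactants: 12 (S)-6-{1-[2-bromo-5-(triisopropylsilyloxy)phenoxy]prop-2-en-1-yl}-2,2-dimethylchroman
Product: 14 (S)-3-[2-bromo-5-(triisopropylsilyloxy)phenoxy]-3-(2,2-dimethylchroman-6-yl)propan-1-ol, via B-alkyl-9-BBN adduct 13 (not isolated)
Conditions: 9-BBN (1.5 equiv), THF, 0 °C → rt; then NaBO3·4H2O, H2O, rt
Reagents that add atoms: sodium perborate tetrahydrate (source of the hydroxyl oxygen), [Na+].[O-]OB=O.O.O.O.O; 9-BBN, C1CCC2CCCC1B2, leaves atoms only in intermediate 13
Why: Hydroboration–oxidation: 9-BBN adds anti-Markovnikov to the monosubstituted alkene and mild perborate oxidation gives the primary alcohol, leaving the aryl bromide, the silyl ether and the benzylic ether centre untouched.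

Step 8
Reactants: 14 (S)-3-[2-bromo-5-(triisopropylsilyloxy)phenoxy]-3-(2,2-dimethylchroman-6-yl)propan-1-ol
Product: 16 (S)-3-[2-bromo-5-(triisopropylsilyloxy)phenoxy]-3-(2,2-dimethylchroman-6-yl)propanoic acid, via aldehyde 15 (not isolated)
Conditions: TEMPO (20 mol%), PhI(OAc)2 (2.2 equiv), MeCN/H2O 1:1, rt
Reagents that add atoms: water, O
Why: Oxoammonium (TEMPO) oxidation with PhI(OAc)2 in aqueous acetonitrile takes the primary alcohol through the aldehyde hydrate to the acid under mildly acidic conditions, in which the β-aryloxy aldehyde cannot undergo base-induced elimination.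

Step 9
Reactants: 16 (S)-3-[2-bromo-5-(triisopropylsilyloxy)phenoxy]-3-(2,2-dimethylchroman-6-yl)propanoic acid
Product: 18 (S)-3-[2-bromo-5-(triisopropylsilyloxy)phenoxy]-3-(2,2-dimethylchroman-6-yl)-N-methoxy-N-methylpropanamide, via acyl imidazole 17 (not isolated)
Conditions: 1,1'-carbonyldiimidazole, CH2Cl2, rt; then MeNH(OMe)·HCl, rt
Reagents that add atoms: N,O-dimethylhydroxylamine hydrochloride, CNOC.Cl; 1,1'-carbonyldiimidazole, O=C(n1ccnc1)n1ccnc1, leaves atoms only in intermediate 17
Why: Amide coupling through the acyl imidazole gives the Weinreb amide without strong base, so the β-aryloxide is not eliminated.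

Step 10
Reactants: 18 (S)-3-[2-bromo-5-(triisopropylsilyloxy)phenoxy]-3-(2,2-dimethylchroman-6-yl)-N-methoxy-N-methylpropanamide
Product: 21 (S)-2-(2,2-dimethylchroman-6-yl)-7-(triisopropylsilyloxy)chroman-4-one, via aryllithium 19 (not isolated), via tetrahedral lithium alkoxide 20 (not isolated)
Conditions: t-BuLi (2.1 equiv), THF/Et2O, −100 °C then −78 °C; AcOH in THF at −78 °C
Reagents that add atoms: none
Why: t-BuLi exchanges the bromine at the future C4a (the second equivalent destroys the t-BuBr formed), and aryllithium 19 adds to the amide carbonyl to give the lithium-chelated tetrahedral adduct 20, which releases the C4 ketone only on the acidic quench. The closest known reaction type is the Parham cyclisation (cycloacylation) of 3-(2-bromoaryloxy)propanoic acid derivatives to chroman-4-ones. Ring C is closed in a 6-exo-trig mode by formation of the C4–C4a bond. No stereocentre is created in the product (the hemiaminal carbon of 20 is transient), and the (S) centre at C2 is carried over because neither the C2–O1 bond nor the C2–H bond takes part. The step needs exchange and ring closure to outrun deprotonation at C3 (which would expel the aryloxide by E1cB) and direct addition of t-BuLi to the amide; the very fast exchange of an aryl bromide at −100 °C, the ortho placement of the carbanion for a six-membered closure, and the para position of the silyloxy group relative to the lithiated carbon (no silyl migration) should secure this. Because the ketone appears only after the base is quenched, ring C is never exposed to conditions for retro-oxa-Michael opening.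

Step 11
Reactants: 21 (S)-2-(2,2-dimethylchroman-6-yl)-7-(triisopropylsilyloxy)chroman-4-one
Product: 22 (S)-2-(2,2-dimethylchroman-6-yl)-7-hydroxychroman-4-one
Conditions: Bu4NF, AcOH (1:1), THF, 0 °C
Reagents that add atoms: none
Why: Fluoride-mediated desilylation buffered with acetic acid should free the C7 phenol without exposing the flavanone to base that could open ring C.

Step 12
Reactants: 23 2-methylbut-3-en-2-ol
Product: 25 tert-butyl (2-methylbut-3-en-2-yl) carbonate, via lithium alkoxide 24 (not isolated)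
Conditions: n-BuLi, THF, 0 °C; then Boc2O, 0 °C → rt
Reagents that add atoms: di-tert-butyl dicarbonate, CC(C)(C)OC(=O)OC(=O)OC(C)(C)C
Why: O-Acylation of the lithium alkoxide of the tertiary allylic alcohol with the dicarbonate gives the mixed carbonate.

Step 13
Reactants: 22 (S)-2-(2,2-dimethylchroman-6-yl)-7-hydroxychroman-4-one; 25 tert-butyl (2-methylbut-3-en-2-yl) carbonate
Product: 26 (S)-2-(2,2-dimethylchroman-6-yl)-7-[(2-methylbut-3-en-2-yl)oxy]chroman-4-one
Conditions: Pd(PPh3)4 (5 mol%), THF, 0 °C
Reagents that add atoms: none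
Why: Decarboxylative Tsuji–Trost allylic etherification: zerovalent palladium ionises the carbonate, the released tert-butoxide deprotonates the phenol, and the phenoxide attacks the more substituted allyl terminus under kinetic control at low temperature, giving the 1,1-dimethylallyl ether with no added base.

Step 14
Reactants: 26 (S)-2-(2,2-dimethylchroman-6-yl)-7-[(2-methylbut-3-en-2-yl)oxy]chroman-4-one
Product: 28 euchrenone a17, via ortho-dienone 27 (not isolated)
Conditions: toluene, 110 °C, sealed tube, base-free glassware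
Reagents that add atoms: none
Why: Aromatic Claisen rearrangement ([3,3]-sigmatropic) of the 1,1-dimethylallyl ether delivers a prenyl group to C8, the ortho position between O1 and O7 favoured by the higher C7–C8 bond order of 4-acylresorcinol ethers, and tautomerisation of the dienone restores the phenol while neutral conditions should leave C2 as (S).

**Compound list**

1 | 4-bromophenol | Oc1ccc(Br)cc1 | starting material
2 | isoprene | C=CC(C)=C | starting material
3 | 4-bromo-2-(3-methylbut-2-en-1-yl)phenol | CC(C)=CCc1cc(Br)ccc1O | intermediate (not isolated)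
4 | 6-bromo-2,2-dimethylchroman | CC1(C)CCc2cc(Br)ccc2O1 | intermediate
5 | ethyl acrylate | C=CC(=O)OCC | starting material
6 | ethyl (E)-3-(2,2-dimethylchroman-6-yl)acrylate | CCOC(=O)/C=C/c1ccc2c(c1)CCC(C)(C)O2 | intermediate
7 | (E)-3-(2,2-dimethylchroman-6-yl)prop-2-en-1-ol | OC/C=C/c1ccc2c(c1)CCC(C)(C)O2 | intermediate
8 | (E)-3-(2,2-dimethylchroman-6-yl)allyl methyl carbonate | COC(=O)OC/C=C/c1ccc2c(c1)CCC(C)(C)O2 | intermediate
9 | 4-bromoresorcinol | Oc1ccc(Br)c(O)c1 | starting material
10 | 2-bromo-5-(triisopropylsilyloxy)phenol | Oc1cc(O[Si](C(C)C)(C(C)C)C(C)C)ccc1Br | intermediate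
11 | lithium 2-bromo-5-(triisopropylsilyloxy)phenoxide | [Li+].[O-]c1cc(O[Si](C(C)C)(C(C)C)C(C)C)ccc1Br | intermediate (not isolated)
12 | (S)-6-{1-[2-bromo-5-(triisopropylsilyloxy)phenoxy]prop-2-en-1-yl}-2,2-dimethylchroman | C=C[C@H](Oc1cc(O[Si](C(C)C)(C(C)C)C(C)C)ccc1Br)c1ccc2c(c1)CCC(C)(C)O2 | intermediate
13 | (S)-9-{3-[2-bromo-5-(triisopropylsilyloxy)phenoxy]-3-(2,2-dimethylchroman-6-yl)propyl}-9-borabicyclo[3.3.1]nonane | B1(CC[C@H](Oc2cc(O[Si](C(C)C)(C(C)C)C(C)C)ccc2Br)c2ccc3c(c2)CCC(C)(C)O3)C2CCCC1CCC2 | intermediate (not isolated)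
14 | (S)-3-[2-bromo-5-(triisopropylsilyloxy)phenoxy]-3-(2,2-dimethylchroman-6-yl)propan-1-ol | OCC[C@H](Oc1cc(O[Si](C(C)C)(C(C)C)C(C)C)ccc1Br)c1ccc2c(c1)CCC(C)(C)O2 | intermediate
15 | (S)-3-[2-bromo-5-(triisopropylsilyloxy)phenoxy]-3-(2,2-dimethylchroman-6-yl)propanal | O=CC[C@H](Oc1cc(O[Si](C(C)C)(C(C)C)C(C)C)ccc1Br)c1ccc2c(c1)CCC(C)(C)O2 | intermediate (not isolated)
16 | (S)-3-[2-bromo-5-(triisopropylsilyloxy)phenoxy]-3-(2,2-dimethylchroman-6-yl)propanoic acid | OC(=O)C[C@H](Oc1cc(O[Si](C(C)C)(C(C)C)C(C)C)ccc1Br)c1ccc2c(c1)CCC(C)(C)O2 | intermediate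
17 | (S)-3-[2-bromo-5-(triisopropylsilyloxy)phenoxy]-3-(2,2-dimethylchroman-6-yl)-1-(imidazol-1-yl)propan-1-one | O=C(C[C@H](Oc1cc(O[Si](C(C)C)(C(C)C)C(C)C)ccc1Br)c1ccc2c(c1)CCC(C)(C)O2)n1ccnc1 | intermediate (not isolated)
18 | (S)-3-[2-bromo-5-(triisopropylsilyloxy)phenoxy]-3-(2,2-dimethylchroman-6-yl)-N-methoxy-N-methylpropanamide | CON(C)C(=O)C[C@H](Oc1cc(O[Si](C(C)C)(C(C)C)C(C)C)ccc1Br)c1ccc2c(c1)CCC(C)(C)O2 | intermediate (key-step precursor)
19 | (S)-3-(2,2-dimethylchroman-6-yl)-3-[2-lithio-5-(triisopropylsilyloxy)phenoxy]-N-methoxy-N-methylpropanamide | CON(C)C(=O)C[C@H](Oc1cc(O[Si](C(C)C)(C(C)C)C(C)C)ccc1[Li])c1ccc2c(c1)CCC(C)(C)O2 | intermediate (not isolated)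
20 | lithium (2S)-2-(2,2-dimethylchroman-6-yl)-4-[methoxy(methyl)amino]-7-(triisopropylsilyloxy)chroman-4-olate (C4 configuration undefined) | [Li+].[O-]C1(N(C)OC)C[C@@H](c2ccc3c(c2)CCC(C)(C)O3)Oc2cc(O[Si](C(C)C)(C(C)C)C(C)C)ccc21 | intermediate (not isolated)
21 | (S)-2-(2,2-dimethylchroman-6-yl)-7-(triisopropylsilyloxy)chroman-4-one | CC(C)[Si](C(C)C)(C(C)C)Oc1ccc2c(c1)O[C@H](c1ccc3c(c1)CCC(C)(C)O3)CC2=O | intermediate (key-step product)
22 | (S)-2-(2,2-dimethylchroman-6-yl)-7-hydroxychroman-4-one | Oc1ccc2c(c1)O[C@H](c1ccc3c(c1)CCC(C)(C)O3)CC2=O | intermediate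
23 | 2-methylbut-3-en-2-ol | CC(C)(O)C=C | starting material
24 | lithium 2-methylbut-3-en-2-olate | [Li+].[O-]C(C)(C)C=C | intermediate (not isolated)
25 | tert-butyl (2-methylbut-3-en-2-yl) carbonate | CC(C)(C)OC(=O)OC(C)(C)C=C | intermediate
26 | (S)-2-(2,2-dimethylchroman-6-yl)-7-[(2-methylbut-3-en-2-yl)oxy]chroman-4-one | C=CC(C)(C)Oc1ccc2c(c1)O[C@H](c1ccc3c(c1)CCC(C)(C)O3)CC2=O | intermediate
27 | (2S)-2-(2,2-dimethylchroman-6-yl)-8-(3-methylbut-2-en-1-yl)-2,3-dihydro-8H-chromene-4,7-dione (C8 configuration undefined) | CC(C)=CCC1C(=O)C=CC2=C1O[C@H](c1ccc3c(c1)CCC(C)(C)O3)CC2=O | intermediate (not isolated)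
28 | euchrenone a17, (S)-2-(2,2-dimethylchroman-6-yl)-7-hydroxy-8-(3-methylbut-2-en-1-yl)chroman-4-one | CC(C)=CCc1c(O)ccc2c1O[C@H](c1ccc3c(c1)CCC(C)(C)O3)CC2=O | target

**Step count and risk**

Total steps: 14. Longest linear sequence: 12 steps (steps 1–4, 6–11, 13 and 14, from 4-bromophenol).

Steps most likely to fail:

1. Step 10 (key step). The amide CH2 may be deprotonated by t-BuLi or by the aryllithium, followed by E1cB loss of the aryloxide, or t-BuLi may add to the amide before exchange. The fallback sets out from acid 16 and cyclises the carboxylate instead of the amide, the original substrate class of the Parham cycloacylation. Treatment with t-BuLi (3.1 equiv) in THF at −100 °C should form lithium (S)-3-[2-bromo-5-(triisopropylsilyloxy)phenoxy]-3-(2,2-dimethylchroman-6-yl)propanoate F4. Exchange then gives lithium (S)-3-(2,2-dimethylchroman-6-yl)-3-[2-lithio-5-(triisopropylsilyloxy)phenoxy]propanoate F5, whose carboxylate has no readily removable α-hydrogen and cannot eliminate. Closure gives dilithium (S)-2-(2,2-dimethylchroman-6-yl)-7-(triisopropylsilyloxy)chroman-4,4-diolate F6, which loses water on AcOH quench and returns to the route at 21.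

2. Step 6. The hindered, weakly nucleophilic ortho-bromophenoxide may react slowly, and the iridium catalyst may re-ionise the electron-rich branched ether, eroding enantiopurity and drifting toward the linear ether. The fallback sets out from cinnamate 6. Copper-catalysed asymmetric conjugate borylation (CuCl, NaOt-Bu, chiral ferrocenyl bisphosphine, B2pin2, MeOH, THF) should give ethyl (R)-3-(2,2-dimethylchroman-6-yl)-3-(4,4,5,5-tetramethyl-1,3,2-dioxaborolan-2-yl)propanoate F1. Perborate oxidation with retention gives ethyl (R)-3-(2,2-dimethylchroman-6-yl)-3-hydroxypropanoate F2. Mitsunobu etherification with phenol 10 (PPh3, diisopropyl azodicarboxylate, toluene, 0 °C) inverts the centre to give ethyl (S)-3-[2-bromo-5-(triisopropylsilyloxy)phenoxy]-3-(2,2-dimethylchroman-6-yl)propanoate F3. Aminolysis with AlMe3 and MeNH(OMe)·HCl in CH2Cl2 returns to the route at 18.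

3. Step 14. The allyl unit may migrate to C6 instead of C8, the tert-allyl group may be lost as isoprene, or prolonged heating may open and reclose ring C and erode the C2 configuration. The fallback sets out from phenol 22. Iodination ortho to the hydroxyl between the two ring oxygens (benzyltrimethylammonium dichloroiodate, NaHCO3, CH2Cl2/MeOH, rt) should give (S)-2-(2,2-dimethylchroman-6-yl)-7-hydroxy-8-iodochroman-4-one F7. Stille coupling with tributyl(3-methylbut-2-en-1-yl)stannane (Pd(PPh3)4, DMF, 80 °C) then places the prenyl group at C8 and returns to the route at 28.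

**Further compounds**

F1 | step 6 | ethyl (R)-3-(2,2-dimethylchroman-6-yl)-3-(4,4,5,5-tetramethyl-1,3,2-dioxaborolan-2-yl)propanoate | CCOC(=O)C[C@@H](B1OC(C)(C)C(C)(C)O1)c1ccc2c(c1)CCC(C)(C)O2
F2 | step 6 | ethyl (R)-3-(2,2-dimethylchroman-6-yl)-3-hydroxypropanoate | CCOC(=O)C[C@@H](O)c1ccc2c(c1)CCC(C)(C)O2
F3 | step 6 | ethyl (S)-3-[2-bromo-5-(triisopropylsilyloxy)phenoxy]-3-(2,2-dimethylchroman-6-yl)propanoate | CCOC(=O)C[C@H](Oc1cc(O[Si](C(C)C)(C(C)C)C(C)C)ccc1Br)c1ccc2c(c1)CCC(C)(C)O2
F4 | step 10 | lithium (S)-3-[2-bromo-5-(triisopropylsilyloxy)phenoxy]-3-(2,2-dimethylchroman-6-yl)propanoate | [Li+].[O-]C(=O)C[C@H](Oc1cc(O[Si](C(C)C)(C(C)C)C(C)C)ccc1Br)c1ccc2c(c1)CCC(C)(C)O2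
F5 | step 10 | lithium (S)-3-(2,2-dimethylchroman-6-yl)-3-[2-lithio-5-(triisopropylsilyloxy)phenoxy]propanoate | [Li+].[O-]C(=O)C[C@H](Oc1cc(O[Si](C(C)C)(C(C)C)C(C)C)ccc1[Li])c1ccc2c(c1)CCC(C)(C)O2
F6 | step 10 | dilithium (S)-2-(2,2-dimethylchroman-6-yl)-7-(triisopropylsilyloxy)chroman-4,4-diolate | [Li+].[Li+].[O-]C1([O-])C[C@@H](c2ccc3c(c2)CCC(C)(C)O3)Oc2cc(O[Si](C(C)C)(C(C)C)C(C)C)ccc21
F7 | step 14 | (S)-2-(2,2-dimethylchroman-6-yl)-7-hydroxy-8-iodochroman-4-one | Oc1ccc2c(c1I)O[C@H](c1ccc3c(c1)CCC(C)(C)O3)CC2=O
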